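**Plan** (ring A = trioxygenated ring, ring B = para-phenylene, ring C = 1,2,3-trisubstituted ring, ring D = meta-phenylene)
- Retrosynthesis: remove three O-benzyl groups; return the (S)-carbinol to the aryl ketone; cut the ring A O–ring B C ether (macrocyclic SNAr); cut ring C CH2–C(=O) (benzylzinc acylation); cut ring D C–CH2 (B-alkyl Suzuki); cut the ring C O–ring D ether (SNAr on a 2-fluorobenzaldehyde).
- Enabling feature: on ring B the ether oxygen is para to the carbinol carbon; as C=O this carbon makes the oxygen-bearing carbon of ring B an acceptor for the ring A phenoxide and later becomes the stereocentre.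
- Forward: the ring A styrene (from methyl gallate) and the ring C–ring D bromide are joined through the CH2CH2 bridge, the 4-fluorophenyl ketone is attached, and the 18-membered ring is closed last at the ring A O–ring B C bond.
- Stereochemistry: the single (S) centre comes from asymmetric transfer hydrogenation of the macrocyclic ketone with the (S,S)-TsDPEN ruthenium catalyst.

Key step: step 13

Remark: the carbinol centre of the target is read as S (OH > ring B carbon > CH2 > H); 2-fluoro-3-hydroxybenzaldehyde and 3-bromophenol are taken as purchasable.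

Step 1
Reactants: 1 methyl gallate
Product: 2 methyl 3,4-bis(benzyloxy)-5-hydroxybenzoate
Conditions: BnBr (2.0 equiv), K2CO3, DMF, rt
Reagents that add atoms: benzyl bromide, BrCc1ccccc1
Why: Williamson etherification under carbonate, in which the 4-OH (para to the ester, most acidic) and then one flanking OH are alkylated, so two equivalents of benzyl bromide should leave a single meta OH free, with mono- and tribenzyl ethers removed by chromatography.

Step 2
Reactants: 2 methyl 3,4-bis(benzyloxy)-5-hydroxybenzoate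
Product: 3 methyl 3,4-bis(benzyloxy)-5-(methoxymethoxy)benzoate
Conditions: MOMCl, iPr2NEt, CH2Cl2, 0 °C to rt
Reagents that add atoms: chloromethyl methyl ether, COCCl
Why: Phenol O-alkylation with an α-chloro ether (MOM acetal formation) gives a group that resists hydride, ylide, borane, zinc reagent and base yet is removed by acid without touching benzyl ethers.

Step 3
Reactants: 3 methyl 3,4-bis(benzyloxy)-5-(methoxymethoxy)benzoate
Product: 4 [3,4-bis(benzyloxy)-5-(methoxymethoxy)phenyl]methanol
Conditions: LiAlH4, THF, 0 °C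
Reagents that add atoms: none
Why: Standard LiAlH4 reduction of an aryl ester to the benzylic alcohol, to which benzyl ethers and the MOM acetal are inert.

Step 4
Reactants: 4 [3,4-bis(benzyloxy)-5-(methoxymethoxy)phenyl]methanol
Product: 5 3,4-bis(benzyloxy)-5-(methoxymethoxy)benzaldehyde
Conditions: MnO2 (activated, excess), CH2Cl2, rt
Reagents that add atoms: none
Why: Heterogeneous MnO2 oxidation is selective for benzylic alcohols and stops at the aldehyde.

Step 5
Reactants: 5 3,4-bis(benzyloxy)-5-(methoxymethoxy)benzaldehyde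
Product: 6 1,2-bis(benzyloxy)-5-ethenyl-3-(methoxymethoxy)benzene
Conditions: Ph3PCH3Br, KOtBu, THF, 0 °C to rt
Reagents that add atoms: methyltriphenylphosphonium bromide, C[P+](c1ccccc1)(c1ccccc1)c1ccccc1.[Br-]
Why: Wittig methylenation of an aromatic aldehyde with the unstabilised ylide gives the terminal styrene, the handle for the two-carbon bridge.

Step 6
Reactants: 7 2-fluoro-3-hydroxybenzaldehyde
Product: 8 3-(benzyloxy)-2-fluorobenzaldehyde
Conditions: BnBr, K2CO3, DMF, rt
Reagents that add atoms: benzyl bromide, BrCc1ccccc1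
Why: Williamson etherification of the phenol at room temperature, where the ortho fluoride is not yet displaced.

Step 7
Reactants: 8 3-(benzyloxy)-2-fluorobenzaldehyde; 9 3-bromophenol
Product: 10 3-(benzyloxy)-2-(3-bromophenoxy)benzaldehyde
Conditions: K2CO3, DMAc, 120 °C
Reagents that add atoms: none
Why: Nucleophilic aromatic substitution (SNAr) in which the ortho formyl group stabilises the Meisenheimer anion and fluoride is the leaving group, so the hindered ring C–O–ring D ether forms without a metal while the unactivated C–Br bond of ring D is kept for the coupling.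

Step 8
Reactants: 10 3-(benzyloxy)-2-(3-bromophenoxy)benzaldehyde
Product: 11 [3-(benzyloxy)-2-(3-bromophenoxy)phenyl]methanol
Conditions: NaBH4, MeOH/THF, 0 °C
Reagents that add atoms: none
Why: Chemoselective NaBH4 reduction removes the aldehyde, which an alkylborane would otherwise reduce, and supplies the benzylic alcohol needed later, leaving the aryl bromide intact.

Step 9
Reactants: 6 1,2-bis(benzyloxy)-5-ethenyl-3-(methoxymethoxy)benzene; 11 [3-(benzyloxy)-2-(3-bromophenoxy)phenyl]methanol
Product: 13 [3-(benzyloxy)-2-(3-{2-[3,4-bis(benzyloxy)-5-(methoxymethoxy)phenyl]ethyl}phenoxy)phenyl]methanol, via B-alkyl-9-BBN adduct 12 (not isolated)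
Conditions: 9-BBN, THF, 0 °C to rt; then 11, PdCl2(dppf) (5 mol%), K3PO4 (aq), THF/DMF, 60 °C
Reagents that add atoms: 9-borabicyclo[3.3.1]nonane (9-BBN), B1C2CCCC1CCC2 (its boron is held only in intermediate 12)
Why: Anti-Markovnikov hydroboration of the styrene with 9-BBN followed by B-alkyl Suzuki–Miyaura coupling with the aryl bromide forms the sp3–sp2 bond and delivers the saturated CH2CH2 bridge directly, so no alkene hydrogenation that would endanger the benzyl ethers is needed and the free benzylic OH is tolerated.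

Step 10
Reactants: 13 [3-(benzyloxy)-2-(3-{2-[3,4-bis(benzyloxy)-5-(methoxymethoxy)phenyl]ethyl}phenoxy)phenyl]methanol
Product: 14 1-(benzyloxy)-3-(bromomethyl)-2-(3-{2-[3,4-bis(benzyloxy)-5-(methoxymethoxy)phenyl]ethyl}phenoxy)benzene
Conditions: CBr4, PPh3, CH2Cl2, 0 °C
Reagents that add atoms: carbon tetrabromide, BrC(Br)(Br)Br
Why: Appel bromination converts the primary benzylic alcohol into the bromide under near-neutral conditions that spare the MOM acetal.

Step 11
Reactants: 14 1-(benzyloxy)-3-(bromomethyl)-2-(3-{2-[3,4-bis(benzyloxy)-5-(methoxymethoxy)phenyl]ethyl}phenoxy)benzene; 15 4-fluorobenzoyl chloride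
Product: 17 2-[3-(benzyloxy)-2-(3-{2-[3,4-bis(benzyloxy)-5-(methoxymethoxy)phenyl]ethyl}phenoxy)phenyl]-1-(4-fluorophenyl)ethan-1-one, via benzylic zinc bromide 16 (not isolated)
Conditions: Zn dust (activated with BrCH2CH2Br and Me3SiCl), THF, 0 °C; then 15 (0.9 equiv), Pd(PPh3)4 (5 mol%), THF, 0 °C to rt
Reagents that add atoms: zinc, [Zn] (held only in intermediate 16)
Why: Direct zinc insertion into the benzylic C–Br bond and palladium-catalysed Negishi acylation with the acid chloride give the aryl benzyl ketone, the organozinc being too unreactive to add to the product ketone or to disturb the aryl fluoride and the ethers.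

Step 12
Reactants: 17 2-[3-(benzyloxy)-2-(3-{2-[3,4-bis(benzyloxy)-5-(methoxymethoxy)phenyl]ethyl}phenoxy)phenyl]-1-(4-fluorophenyl)ethan-1-one
Product: 18 2-[3-(benzyloxy)-2-(3-{2-[3,4-bis(benzyloxy)-5-hydroxyphenyl]ethyl}phenoxy)phenyl]-1-(4-fluorophenyl)ethan-1-one
Conditions: HCl (3 M in MeOH), THF, 40 °C
Reagents that add atoms: none
Why: Acid-catalysed methanolysis of the MOM acetal frees the single ring A phenol, while benzyl and diaryl ethers, the ketone and the C–F bond are stable to dilute HCl.

Step 13
Reactants: 18 2-[3-(benzyloxy)-2-(3-{2-[3,4-bis(benzyloxy)-5-hydroxyphenyl]ethyl}phenoxy)phenyl]-1-(4-fluorophenyl)ethan-1-one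
Product: 19 tri-O-benzyl macrocyclic ketone (18-membered ring; the ring A oxygen now bonded to the ring B carbon para to C=O)
Conditions: Cs2CO3 (3 equiv), degassed DMSO, 90 °C, syringe-pump addition to about 2 mM, argon
Reagents that add atoms: none
Why: Cs2CO3 turns the lone phenol of ring A into its phenoxide, which adds to the fluorine-bearing carbon of ring B to give a Meisenheimer anion whose charge is carried by the para carbonyl oxygen, and expulsion of fluoride re-aromatises ring B (SNAr, addition–elimination). The closest known reaction type is the phenoxide/4-fluoroaryl ketone etherification that builds poly(aryl ether ketone)s and their macrocyclic oligomers. The 18-membered ring closes by intramolecular O-arylation at an sp2 carbon, a macro-etherification that slow addition at high dilution should favour over oligomerisation. No stereocentre is formed. The step needs O-arylation at this one fluoride only, which the substrate secures because ring A carries the sole free OH and no other ring bears an activating group. The enolate that carbonate may also form is a reversible bystander, since its carbon cannot reach the fluoride on its own benzoyl ring and its intermolecular reactions are held back by dilution and exclusion of air.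

Step 14
Reactants: 19 tri-O-benzyl macrocyclic ketone
Product: 20 tri-O-benzyl macrocyclic (S)-carbinol
Conditions: RuCl[(S,S)-TsDPEN](p-cymene) (3 mol%), HCO2H/Et3N 5:2, DMF, 40 °C
Reagents that add atoms: none
Why: Noyori–Ikariya asymmetric transfer hydrogenation, in which the ruthenium hydride of the (S,S)-TsDPEN complex delivers hydride in an outer-sphere transition state with ring B held against the p-cymene ligand, should give the S carbinol by the same facial rule that turns acetophenone into (S)-1-phenylethanol, the CH2–ring C arm taking the place of the methyl group.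

Step 15
Reactants: 20 tri-O-benzyl macrocyclic (S)-carbinol
Product: 21 target, (S)-configured macrocyclic tetraol CNP0356934.1
Conditions: H2 (1 atm), 10% Pd/C, EtOAc/MeOH, rt
Reagents that add atoms: none
Why: Palladium-catalysed hydrogenolysis cleaves the three benzyl ethers under neutral conditions at room temperature, where the secondary benzylic C–OH bond and hence the stereocentre should persist if the reaction is stopped at the uptake of three equivalents.

**Compound list**
1 | methyl gallate | COC(=O)c1cc(O)c(O)c(O)c1 | starting material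
2 | methyl 3,4-bis(benzyloxy)-5-hydroxybenzoate | COC(=O)c1cc(O)c(OCc2ccccc2)c(OCc2ccccc2)c1 | intermediate
3 | methyl 3,4-bis(benzyloxy)-5-(methoxymethoxy)benzoate | COC(=O)c1cc(OCOC)c(OCc2ccccc2)c(OCc2ccccc2)c1 | intermediate
4 | [3,4-bis(benzyloxy)-5-(methoxymethoxy)phenyl]methanol | OCc1cc(OCOC)c(OCc2ccccc2)c(OCc2ccccc2)c1 | intermediate
5 | 3,4-bis(benzyloxy)-5-(methoxymethoxy)benzaldehyde | O=Cc1cc(OCOC)c(OCc2ccccc2)c(OCc2ccccc2)c1 | intermediate
6 | 1,2-bis(benzyloxy)-5-ethenyl-3-(methoxymethoxy)benzene | C=Cc1cc(OCOC)c(OCc2ccccc2)c(OCc2ccccc2)c1 | intermediate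
7 | 2-fluoro-3-hydroxybenzaldehyde | O=Cc1cccc(O)c1F | starting material
8 | 3-(benzyloxy)-2-fluorobenzaldehyde | O=Cc1cccc(OCc2ccccc2)c1F | intermediate
9 | 3-bromophenol | Oc1cccc(Br)c1 | starting material
10 | 3-(benzyloxy)-2-(3-bromophenoxy)benzaldehyde | O=Cc1cccc(OCc2ccccc2)c1Oc1cccc(Br)c1 | intermediate
11 | [3-(benzyloxy)-2-(3-bromophenoxy)phenyl]methanol | OCc1cccc(OCc2ccccc2)c1Oc1cccc(Br)c1 | intermediate
12 | 9-{2-[3,4-bis(benzyloxy)-5-(methoxymethoxy)phenyl]ethyl}-9-borabicyclo[3.3.1]nonane (not isolated) | COCOc1cc(CCB2C3CCCC2CCC3)cc(OCc2ccccc2)c1OCc1ccccc1 | intermediate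
13 | [3-(benzyloxy)-2-(3-{2-[3,4-bis(benzyloxy)-5-(methoxymethoxy)phenyl]ethyl}phenoxy)phenyl]methanol | OCc1cccc(OCc2ccccc2)c1Oc1cccc(c1)CCc1cc(OCOC)c(OCc2ccccc2)c(OCc2ccccc2)c1 | intermediate
14 | 1-(benzyloxy)-3-(bromomethyl)-2-(3-{2-[3,4-bis(benzyloxy)-5-(methoxymethoxy)phenyl]ethyl}phenoxy)benzene | BrCc1cccc(OCc2ccccc2)c1Oc1cccc(c1)CCc1cc(OCOC)c(OCc2ccccc2)c(OCc2ccccc2)c1 | intermediate
15 | 4-fluorobenzoyl chloride | O=C(Cl)c1ccc(F)cc1 | starting material
16 | {[3-(benzyloxy)-2-(3-{2-[3,4-bis(benzyloxy)-5-(methoxymethoxy)phenyl]ethyl}phenoxy)phenyl]methyl}zinc bromide (not isolated) | Br[Zn]Cc1cccc(OCc2ccccc2)c1Oc1cccc(c1)CCc1cc(OCOC)c(OCc2ccccc2)c(OCc2ccccc2)c1 | intermediate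
17 | 2-[3-(benzyloxy)-2-(3-{2-[3,4-bis(benzyloxy)-5-(methoxymethoxy)phenyl]ethyl}phenoxy)phenyl]-1-(4-fluorophenyl)ethan-1-one | Fc1ccc(cc1)C(=O)Cc1cccc(OCc2ccccc2)c1Oc1cccc(c1)CCc1cc(OCOC)c(OCc2ccccc2)c(OCc2ccccc2)c1 | intermediate
18 | 2-[3-(benzyloxy)-2-(3-{2-[3,4-bis(benzyloxy)-5-hydroxyphenyl]ethyl}phenoxy)phenyl]-1-(4-fluorophenyl)ethan-1-one (seco phenol) | Fc1ccc(cc1)C(=O)Cc1cccc(OCc2ccccc2)c1Oc1cccc(c1)CCc1cc(O)c(OCc2ccccc2)c(OCc2ccccc2)c1 | intermediate
19 | tri-O-benzyl macrocyclic ketone (18-membered) | O=C1Cc2cccc(OCc3ccccc3)c2Oc2cccc(c2)CCc2cc(OCc3ccccc3)c(OCc3ccccc3)c(c2)Oc2ccc1cc2 | intermediate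
20 | tri-O-benzyl macrocyclic (S)-carbinol | c1ccccc1COc1cc2cc(c1OCc1ccccc1)Oc1ccc(cc1)[C@@H](O)Cc1cccc(OCc3ccccc3)c1Oc1cccc(c1)CC2 | intermediate
21 | (S)-macrocyclic tetraol CNP0356934.1 | Oc1cc2cc(c1O)Oc1ccc(cc1)[C@@H](O)Cc1cccc(O)c1Oc1cccc(c1)CC2 | target

**Step count:** 15 steps in total; longest linear sequence 12 steps (steps 1–5 and 9–15, from methyl gallate); the ring C–ring D branch (steps 6–8) joins at step 9.

**Steps most likely to fail**

Step 13. Ring closure may be too slow with a single para ketone as activator, so oligomerisation and enolate-derived decay could outrun it. The fallback strengthens the acceptor with an ortho nitro group. It sets out from bromide 14: zinc insertion as in step 11 and Pd(PPh3)4-catalysed acylation with purchasable 4-fluoro-3-nitrobenzoyl chloride should give the MOM-protected 4-fluoro-3-nitrophenyl ketone F1. HCl/MeOH should then free the nitro seco phenol F2. K2CO3 in DMF at room temperature and high dilution should close the same O–C bond to the macrocyclic nitro ketone F3. Fe/NH4Cl in aqueous EtOH should reduce it to the macrocyclic aniline F4. One equivalent of NaNO2 with HCl in THF/H2O at 0 °C should give the macrocyclic diazonium chloride F5 (not isolated), which H3PO2 reduces in the same flask. The sequence comes back to the route at 19.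

Step 14. Facial discrimination may be poor if the macrocycle prevents ring B from lying against the arene ligand of the catalyst. The fallback secures the centre by resolution instead of catalysis. It sets out from 19: NaBH4 should give the racemic macrocyclic alcohol F6. Esterification with (S)-O-methylmandelic acid (EDC, DMAP) should give two diastereomers, the (S)-carbinol (S)-O-methylmandelate F7 and the (R)-carbinol (S)-O-methylmandelate F8, to be separated by chromatography. LiOH in THF/H2O should cleave F7 and bring the route back at 20.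

Step 11. Wurtz homocoupling during zinc insertion, or zinc-halide-promoted acyl cleavage of the MOM acetal, may erode the ketone synthesis. The fallback reverses the polarity (Corey–Seebach). 4-Fluorobenzaldehyde and propane-1,3-dithiol (BF3·OEt2) should give 2-(4-fluorophenyl)-1,3-dithiane F9. n-BuLi in THF at −78 °C should give 2-(4-fluorophenyl)-2-lithio-1,3-dithiane F10 (not isolated), which bromide 14 alkylates to the 2-aryl-2-benzyl dithiane F11. MeI/CaCO3 in aqueous MeCN should unmask the carbonyl and bring the route back at 17.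

**Further compounds**
F1 | step 13 | 2-[3-(benzyloxy)-2-(3-{2-[3,4-bis(benzyloxy)-5-(methoxymethoxy)phenyl]ethyl}phenoxy)phenyl]-1-(4-fluoro-3-nitrophenyl)ethan-1-one | [O-][N+](=O)c1cc(ccc1F)C(=O)Cc1cccc(OCc2ccccc2)c1Oc1cccc(c1)CCc1cc(OCOC)c(OCc2ccccc2)c(OCc2ccccc2)c1
F2 | step 13 | 2-[3-(benzyloxy)-2-(3-{2-[3,4-bis(benzyloxy)-5-hydroxyphenyl]ethyl}phenoxy)phenyl]-1-(4-fluoro-3-nitrophenyl)ethan-1-one | [O-][N+](=O)c1cc(ccc1F)C(=O)Cc1cccc(OCc2ccccc2)c1Oc1cccc(c1)CCc1cc(O)c(OCc2ccccc2)c(OCc2ccccc2)c1
F3 | step 13 | tri-O-benzyl macrocyclic ketone with NO2 on ring B ortho to the ether oxygen | O=C1Cc2cccc(OCc3ccccc3)c2Oc2cccc(c2)CCc2cc(OCc3ccccc3)c(OCc3ccccc3)c(c2)Oc2ccc1cc2[N+](=O)[O-]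
F4 | step 13 | tri-O-benzyl macrocyclic ketone with NH2 on ring B ortho to the ether oxygen | O=C1Cc2cccc(OCc3ccccc3)c2Oc2cccc(c2)CCc2cc(OCc3ccccc3)c(OCc3ccccc3)c(c2)Oc2ccc1cc2N
F5 | step 13 | diazonium chloride of F4 (not isolated) | O=C1Cc2cccc(OCc3ccccc3)c2Oc2cccc(c2)CCc2cc(OCc3ccccc3)c(OCc3ccccc3)c(c2)Oc2ccc1cc2[N+]#N.[Cl-]
F6 | step 14 | racemic tri-O-benzyl macrocyclic carbinol | c1ccccc1COc1cc2cc(c1OCc1ccccc1)Oc1ccc(cc1)C(O)Cc1cccc(OCc3ccccc3)c1Oc1cccc(c1)CC2
F7 | step 14 | (S)-carbinol (S)-O-methylmandelate of the tri-O-benzyl macrocycle | c1ccccc1COc1cc2cc(c1OCc1ccccc1)Oc1ccc(cc1)[C@@H](OC(=O)[C@@H](OC)c1ccccc1)Cc1cccc(OCc3ccccc3)c1Oc1cccc(c1)CC2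
F8 | step 14 | (R)-carbinol (S)-O-methylmandelate of the tri-O-benzyl macrocycle | c1ccccc1COc1cc2cc(c1OCc1ccccc1)Oc1ccc(cc1)[C@H](OC(=O)[C@@H](OC)c1ccccc1)Cc1cccc(OCc3ccccc3)c1Oc1cccc(c1)CC2
F9 | step 11 | 2-(4-fluorophenyl)-1,3-dithiane | Fc1ccc(cc1)C1SCCCS1
F10 | step 11 | 2-(4-fluorophenyl)-2-lithio-1,3-dithiane (not isolated) | [Li]C1(SCCCS1)c1ccc(F)cc1
F11 | step 11 | 2-{[3-(benzyloxy)-2-(3-{2-[3,4-bis(benzyloxy)-5-(methoxymethoxy)phenyl]ethyl}phenoxy)phenyl]methyl}-2-(4-fluorophenyl)-1,3-dithiane | Fc1ccc(cc1)C1(SCCCS1)Cc1cccc(OCc2ccccc2)c1Oc1cccc(c1)CCc1cc(OCOC)c(OCc2ccccc2)c(OCc2ccccc2)c1
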